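The synthesis rests on the O1–C2 bond of the pyranone ring C. Cutting it gives an achiral chalcone, 2',6'-dihydroxy-4'-methoxy-3',5'-bis(2-hydroxybenzyl)chalcone. Its ring A has a local twofold axis through C1' and C4'. Both ortho hydroxyls (future O1 and 5-OH) and both benzyl arms (future C6 and C8 substituents) are therefore equivalent, and ring closure poses one question only: the face of C-β. A chalcone isomerase answers it. It closes ring C by oxa-Michael addition and sets C2 as S in one protecting-group-free operation, which small catalysts do not achieve selectively on unactivated chalcones. The chalcone is assembled in two steps from an acetophenone, salicyl alcohol and benzaldehyde.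

Key step: step 3

Assumption: a chalcone isomerase that tolerates the 3',5'-dibenzylated, 4'-O-methylated ring A is taken to be found by screening natural type I, type II and bacterial enzymes or variants with a widened A-ring pocket. The unsubstituted B ring of 9 is the one already accepted in pinocembrin chalcone.

Step 1
Reactants: 1 2',6'-dihydroxy-4'-methoxyacetophenone; 2 2-hydroxybenzyl alcohol (salicyl alcohol, 2.3 equiv)
Product: 5 1-[2,6-dihydroxy-3,5-bis(2-hydroxybenzyl)-4-methoxyphenyl]ethan-1-one, via ortho-quinone methide 3 (not isolated), via monobenzylated acetophenone 4 (not isolated)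
Conditions: ZnCl2 (anhydrous, 3 equiv), 1,4-dioxane, reflux, slow addition of 2
Reagents that add atoms: none
Why: This is a Friedel–Crafts ortho-hydroxybenzylation through an ortho-quinone methide, in which zinc chloride dehydrates 2 to 3 and 3 is trapped first at C3' and then at C5', the only free and mutually equivalent ring carbons of 1, each activated by ortho and para oxygen, so exhaustive alkylation can give only one constitution.

Step 2
Reactants: 5 1-[2,6-dihydroxy-3,5-bis(2-hydroxybenzyl)-4-methoxyphenyl]ethan-1-one; 6 benzaldehyde (1.3 equiv)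
Product: 9 (E)-1-[2,6-dihydroxy-3,5-bis(2-hydroxybenzyl)-4-methoxyphenyl]-3-phenylprop-2-en-1-one, via pentalithium enolate 7 (not isolated), via pentalithium aldolate 8 (not isolated)
Conditions: LiHMDS (5.5 equiv), THF, −78 to 0 °C; 6, −78 °C to rt; poured into 1 M HCl at 0 °C; rapid chromatography below 25 °C to remove any ring-closed material
Reagents that add atoms: none
Why: This is a Claisen–Schmidt condensation on the unprotected polyhydroxyacetophenone polyanion, in which the amide base masks the four phenols as lithium phenoxides and enolises the acetyl group, aldol addition to the non-enolisable aldehyde and E1cB loss of lithium hydroxide give the favoured E-enone, and the enone stays ring-open as its chelated diphenoxide until the cold acid quench.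

Step 3
Reactants: 9 (E)-1-[2,6-dihydroxy-3,5-bis(2-hydroxybenzyl)-4-methoxyphenyl]-3-phenylprop-2-en-1-one
Product: 11 (2S)-5-hydroxy-6,8-bis(2-hydroxybenzyl)-7-methoxy-2-phenylchroman-4-one (7-methoxydichamanetin), via enzyme-bound flavanone enol 10 (not isolated)
Conditions: chalcone isomerase (chalcone–flavanone isomerase, intramolecular lyase, EC 5.5.1.6, recombinant, cat.), MES buffer pH 6.5, 10% DMSO, hydroxypropyl-β-cyclodextrin, 15 °C, dark, N2, slow feed of 9; EtOAc extraction at pH 5
Reagents that add atoms: none
Why: The enzyme binds 9 in a folded conformation with one 2'-hydroxyl ionised, the phenoxide adds to C-β in an intramolecular oxa-Michael addition, and the enol(ate) 10, stabilised by the hydrogen-bond network of the active site, is protonated at C3. The closest known reaction type is the chalcone isomerase cyclisation of 2',6'-dihydroxychalcones such as naringenin chalcone and pinocembrin chalcone to (2S)-flavanones. Ring C closes in the 6-endo-trig mode by formation of O1–C2. C2, the only stereocentre, is controlled by the chiral pocket, which exposes only the Si face of C-β (Ph > C-α > H) to the phenoxide and so should give S. Regioselectivity needs no control because the twofold axis of ring A makes both ortho hydroxyls and both benzyl arms equivalent, and the pendant phenols cannot compete because they would have to close ten-membered rings. The selectivity to be secured is enzymatic over uncatalysed racemic closure, which is served by pH 6.5 (little free phenoxide in solution), slow feeding, low temperature and a mildly acidic work-up under which the 5-OH···O=C4 hydrogen-bonded flavanone should not reopen.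

Compound list
1 | 2',6'-dihydroxy-4'-methoxyacetophenone | CC(=O)c1c(O)cc(OC)cc1O | starting material
2 | 2-hydroxybenzyl alcohol (salicyl alcohol) | OCc1ccccc1O | starting material
3 | ortho-quinone methide (6-methylidenecyclohexa-2,4-dien-1-one) | C=C1C=CC=CC1=O | intermediate
4 | 1-[2,6-dihydroxy-3-(2-hydroxybenzyl)-4-methoxyphenyl]ethan-1-one | CC(=O)c1c(O)cc(OC)c(Cc2ccccc2O)c1O | intermediate
5 | 1-[2,6-dihydroxy-3,5-bis(2-hydroxybenzyl)-4-methoxyphenyl]ethan-1-one | CC(=O)c1c(O)c(Cc2ccccc2O)c(OC)c(Cc2ccccc2O)c1O | intermediate
6 | benzaldehyde | O=Cc1ccccc1 | starting material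
7 | pentalithium salt of 5 (four phenoxides and the methyl ketone enolate) | [Li+].[Li+].[Li+].[Li+].[Li+].C=C([O-])c1c([O-])c(Cc2ccccc2[O-])c(OC)c(Cc2ccccc2[O-])c1[O-] | intermediate
8 | pentalithium aldolate (racemic β-alkoxide of the aldol adduct, four phenoxides) | [Li+].[Li+].[Li+].[Li+].[Li+].[O-]C(CC(=O)c1c([O-])c(Cc2ccccc2[O-])c(OC)c(Cc2ccccc2[O-])c1[O-])c1ccccc1 | intermediate
9 | (E)-2',6'-dihydroxy-4'-methoxy-3',5'-bis(2-hydroxybenzyl)chalcone | O=C(/C=C/c1ccccc1)c1c(O)c(Cc2ccccc2O)c(OC)c(Cc2ccccc2O)c1O | intermediate
10 | (2S)-6,8-bis(2-hydroxybenzyl)-7-methoxy-2-phenyl-2H-chromene-4,5-diol (enzyme-bound enol, drawn neutral) | COc1c(Cc2ccccc2O)c(O)c2c(c1Cc1ccccc1O)O[C@H](c1ccccc1)C=C2O | intermediate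
11 | (2S)-5-hydroxy-6,8-bis(2-hydroxybenzyl)-7-methoxy-2-phenylchroman-4-one (7-methoxydichamanetin) | COc1c(Cc2ccccc2O)c(O)c2c(c1Cc1ccccc1O)O[C@H](c1ccccc1)CC2=O | target

Total step count: 3. Longest linear sequence: 3.

Steps most likely to fail

Risk 1 (step 3). The bulky, poorly soluble chalcone may be bound or turned over slowly. The uncatalysed closure through the free phenoxide would then compete and erode the enantiomeric purity. The fallback replaces asymmetric catalysis with racemic closure and resolution. It sets out from 9, which is cyclised without enzyme (NaOAc, EtOH, reflux) to the racemic flavanone F1. Preparative chromatography on a polysaccharide chiral stationary phase separates F1 into 11 and the (2R)-enantiomer F2. F2 is recycled by retro-oxa-Michael ring opening (aq. KOH, then cold acidification) to 9. The fallback comes back to the route at 11.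

Risk 2 (step 2). There are four ways this step may go wrong.
- The pentalithium salt may precipitate.
- Enolisation or dehydration of the aldolate may stall.
- The amide base may consume the aldehyde.
- Partial ring closure may occur on quenching.

The fallback uses protecting groups and sets out from 5. All four phenols are masked (NaH, MOMCl, DMF, 0 °C to rt) to give the tetrakis(methoxymethyl) ether F3. A classical Claisen–Schmidt condensation with 6 (KOH, EtOH, rt) gives the protected (E)-chalcone F4. Brief acid methanolysis (3 M HCl, MeOH–THF, 40 °C, stopped at full deprotection, cold work-up) comes back to the route at 9.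

Risk 3 (step 1). The quinone methide may oligomerise, the alkylation may stop at the mono stage, or the pendant phenol rings may be over-alkylated. The fallback replaces electrophilic substitution with cross-coupling and sets out from 1.
- Double iodination (NIS, MeCN, rt) gives the 3',5'-diiodoacetophenone F5.
- Benzylation (BnBr, K2CO3, DMF, 60 °C) gives its bis(benzyl ether) F6.
- Twofold Negishi coupling (Pd(OAc)2, SPhos, THF, 50 °C) with [2-(benzyloxy)benzyl]zinc chloride F7, made from commercial 2-(benzyloxy)benzyl chloride, Zn dust and LiCl in THF, gives the tetrabenzyl ether F8.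
- Hydrogenolysis (H2, Pd/C, EtOAc) comes back to the route at 5.

Further compounds
F1 | step 3 | racemic 5-hydroxy-6,8-bis(2-hydroxybenzyl)-7-methoxy-2-phenylchroman-4-one | COc1c(Cc2ccccc2O)c(O)c2c(c1Cc1ccccc1O)OC(c1ccccc1)CC2=O
F2 | step 3 | (2R)-5-hydroxy-6,8-bis(2-hydroxybenzyl)-7-methoxy-2-phenylchroman-4-one | COc1c(Cc2ccccc2O)c(O)c2c(c1Cc1ccccc1O)O[C@@H](c1ccccc1)CC2=O
F3 | step 2 | 1-{4-methoxy-2,6-bis(methoxymethoxy)-3,5-bis[2-(methoxymethoxy)benzyl]phenyl}ethan-1-one | CC(=O)c1c(OCOC)c(Cc2ccccc2OCOC)c(OC)c(Cc2ccccc2OCOC)c1OCOC
F4 | step 2 | (E)-1-{4-methoxy-2,6-bis(methoxymethoxy)-3,5-bis[2-(methoxymethoxy)benzyl]phenyl}-3-phenylprop-2-en-1-one | O=C(/C=C/c1ccccc1)c1c(OCOC)c(Cc2ccccc2OCOC)c(OC)c(Cc2ccccc2OCOC)c1OCOC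
F5 | step 1 | 1-(2,6-dihydroxy-3,5-diiodo-4-methoxyphenyl)ethan-1-one | CC(=O)c1c(O)c(I)c(OC)c(I)c1O
F6 | step 1 | 1-[2,6-bis(benzyloxy)-3,5-diiodo-4-methoxyphenyl]ethan-1-one | CC(=O)c1c(OCc2ccccc2)c(I)c(OC)c(I)c1OCc1ccccc1
F7 | step 1 | [2-(benzyloxy)benzyl]zinc chloride | Cl[Zn]Cc1ccccc1OCc1ccccc1
F8 | step 1 | 1-{2,6-bis(benzyloxy)-3,5-bis[2-(benzyloxy)benzyl]-4-methoxyphenyl}ethan-1-one | CC(=O)c1c(OCc2ccccc2)c(Cc2ccccc2OCc2ccccc2)c(OC)c(Cc2ccccc2OCc2ccccc2)c1OCc1ccccc1
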